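**Retrosynthetic overview**
- The strategy rests on the trans-fused α-methylene-γ-butyrolactone (O–C6, C7, C11=C13, C12=O) that sits on the C6–C7 bond of the ten-membered carbocycle C1–C10. This motif is the imprint of a 2-(methoxycarbonyl)allyl metal attacking a C6 aldehyde through its γ-carbon C7.
- Late stage: the C9 hydroxyl is released from a TBS ether, and the C8 angelate is made from a PMB ether (DDQ, then angeloylation with bought angelic acid).
- Key disconnection: C6–C7, with O6–C12 closing directly afterwards, leads to an acyclic ω-formyl (Z)-2-(bromomethyl)enoate. This comes from a C7 aldehyde and methyl acrylate (Morita–Baylis–Hillman, then bromination with allylic transposition).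
- The C8/C9 syn-diol comes from a reagent-controlled (Z)-γ-alkoxyallylboration of a C9 ynal. The C1=C10 enoate comes from the alkyne (syn hydrostannation, iodination, lithiation, carboxylation). C1–C6 and the C4 methyl come from (S)-citronellal.
- Ring order: no ring exists before the key step; the ten-membered carbocycle closes first (C6–C7) and the five-membered lactone (O6–C12) follows in the same flask.

Key step: step 16

Remark: germacrane numbering is used for every intermediate (C1–C10 the future ring carbons, C11–C13 the lactone carbons, C14 the ester carbon on C10, C15 the methyl on C4). A CIP letter quoted for one atom can change between intermediates when a neighbouring group changes, although the spatial arrangement is kept.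
Remark: (+)-Ipc2BOMe, the antipode made from (−)-α-pinene, is taken as the one that delivers the allyl group to the Re face of the ynal (8S,9S product).

Step 1
Reactants: 1 (S)-citronellal [(3S)-3,7-dimethyloct-6-enal]
Product: 2 (6S)-8,8-dimethoxy-2,6-dimethyloct-2-ene
Conditions: HC(OMe)3, MeOH, PPTS (cat.), rt
Reagents that add atoms: trimethyl orthoformate COC(OC)OC; methanol CO
Why: Acid-catalysed acetalisation with the orthoformate as water scavenger masks the future C6 aldehyde, the mild catalyst avoids the carbonyl-ene cyclisation of citronellal, and C4 is untouched.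

Step 2
Reactants: 2 (6S)-8,8-dimethoxy-2,6-dimethyloct-2-ene
Product: 4 (4S)-6,6-dimethoxy-4-methylhexanal, via ozonide 3 (not isolated)
Conditions: O3, CH2Cl2, −78 °C; then PPh3, −78 °C to rt
Reagents that add atoms: ozone [O-][O+]=O
Why: Ozonolysis of the only alkene with reductive cleavage of the ozonide should give the C1 aldehyde, the acetal being inert and C4 not enolisable.

Step 3
Reactants: 4 (4S)-6,6-dimethoxy-4-methylhexanal
Product: 5 (5S)-7,7-dimethoxy-5-methylhept-1-yne
Conditions: dimethyl (1-diazo-2-oxopropyl)phosphonate, K2CO3, MeOH, 0 °C to rt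
Reagents that add atoms: dimethyl (1-diazo-2-oxopropyl)phosphonate COP(=O)(OC)C(=[N+]=[N-])C(C)=O
Why: The Ohira–Bestmann alkynylation (Seyferth–Gilbert homologation) converts the aldehyde into the terminal alkyne under mildly basic conditions that the acetal tolerates, adding C10.

Step 4
Reactants: 5 (5S)-7,7-dimethoxy-5-methylhept-1-yne
Product: 7 (6S)-8,8-dimethoxy-6-methyloct-2-ynal, via lithium acetylide 6 (not isolated)
Conditions: n-BuLi, THF, −78 °C; DMF, −78 to 0 °C; inverse quench into cold aq. KH2PO4
Reagents that add atoms: N,N-dimethylformamide CN(C)C=O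
Why: Formylation of the lithium acetylide with DMF gives the C9 ynal, and the buffered inverse quench releases it without conjugate addition of dimethylamine or loss of the acetal.

Step 5
Reactants: 8 allyl alcohol (prop-2-en-1-ol)
Product: 10 allyl 4-methoxybenzyl ether, via sodium allyloxide 9 (not isolated)
Conditions: NaH, THF–DMF, 0 °C; 4-methoxybenzyl chloride, Bu4NI (cat.), rt
Reagents that add atoms: 4-methoxybenzyl chloride COc1ccc(CCl)cc1
Why: Williamson ether synthesis of the alkoxide with the reactive benzylic chloride.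

Step 6
Reactants: 7 (6S)-8,8-dimethoxy-6-methyloct-2-ynal; 10 allyl 4-methoxybenzyl ether
Product: 14 (3S,4S,9S)-11,11-dimethoxy-3-[(4-methoxybenzyl)oxy]-9-methylundec-1-en-5-yn-4-ol (germacrane 8S,9S,4S), via allyllithium 11 (not isolated), via allylborane 12 (not isolated), via borinate 13 (not isolated)
Conditions: 10, s-BuLi, THF, −78 °C; (+)-Ipc2BOMe, −78 °C; BF3·OEt2; 7, −78 °C; then aq. NaOH, H2O2, 0 °C to rt
Reagents that add atoms: none
Why: Brown (Z)-γ-alkoxyallylboration, in which the chelated Z-allyllithium is borylated and the resulting allylborane adds to the ynal through a chair Zimmerman–Traxler transition state, so that the Z enol ether geometry sets the syn C8/C9 relationship and the isopinocampheyl groups select the Re face of the aldehyde (8S,9S).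

Step 7
Reactants: 14 (3S,4S,9S)-11,11-dimethoxy-3-[(4-methoxybenzyl)oxy]-9-methylundec-1-en-5-yn-4-ol
Product: 15 (3S,4R,5E,9S)-11,11-dimethoxy-3-[(4-methoxybenzyl)oxy]-9-methyl-5-(tributylstannyl)undeca-1,5-dien-4-ol (tin on C10, hydrogen on C1)
Conditions: Bu3SnH, PdCl2(PPh3)2 (cat.), THF, 0 °C to rt
Reagents that add atoms: tributyltin hydride CCCC[SnH](CCCC)CCCC
Why: Palladium-catalysed hydrostannation adds H and Sn syn, and with the free α-branched propargylic alcohol the tin should go to the carbon next to the carbinol (C10), which places C2 and C9 cis on the new alkene (the distal regioisomer is removed by chromatography).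

Step 8
Reactants: 15 (3S,4R,5E,9S)-11,11-dimethoxy-3-[(4-methoxybenzyl)oxy]-9-methyl-5-(tributylstannyl)undeca-1,5-dien-4-ol
Product: 16 (3S,4R,5E,9S)-5-iodo-11,11-dimethoxy-3-[(4-methoxybenzyl)oxy]-9-methylundeca-1,5-dien-4-ol
Conditions: iodine, CH2Cl2, 0 °C; aq. Na2S2O3
Reagents that add atoms: iodine II
Why: Iododestannylation is an ipso substitution at the tin-bearing carbon with retention of alkene geometry, and the isolated vinyl group, the PMB ether and the acetal are not attacked at 0 °C.

Step 9
Reactants: 16 (3S,4R,5E,9S)-5-iodo-11,11-dimethoxy-3-[(4-methoxybenzyl)oxy]-9-methylundeca-1,5-dien-4-ol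
Product: 17 tert-butyl{[(3S,4R,5E,9S)-5-iodo-11,11-dimethoxy-3-[(4-methoxybenzyl)oxy]-9-methylundeca-1,5-dien-4-yl]oxy}dimethylsilane
Conditions: TBSCl, imidazole, DMF, rt to 40 °C
Reagents that add atoms: tert-butyldimethylsilyl chloride CC(C)(C)[Si](C)(C)Cl
Why: Standard silylation of the secondary allylic alcohol, done after the bulky stannyl group is gone and with the chloride and imidazole because a silyl triflate would attack the dimethyl acetal.

Step 10
Reactants: 17 the C9 TBS ether of the C10 alkenyl iodide
Product: 19 methyl (2E,6S)-2-[(1S,2S)-1-[(tert-butyldimethylsilyl)oxy]-2-[(4-methoxybenzyl)oxy]but-3-en-1-yl]-8,8-dimethoxy-6-methyloct-2-enoate, via alkenyllithium 18 (not isolated)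
Conditions: t-BuLi (2.1 equiv), Et2O, −78 °C; ClCO2Me, −78 to 0 °C
Reagents that add atoms: methyl chloroformate COC(=O)Cl
Why: Iodine–lithium exchange gives an alkenyllithium that is configurationally stable at −78 °C and is acylated by methyl chloroformate with retention, so the ester ends on C10 cis to H1 and C2 stays cis to C9.

Step 11
Reactants: 19 the C10 methyl enoate bearing the terminal vinyl group
Product: 20 methyl (2E,6S)-2-[(1S,2S)-1-[(tert-butyldimethylsilyl)oxy]-3,4-dihydroxy-2-[(4-methoxybenzyl)oxy]butyl]-8,8-dimethoxy-6-methyloct-2-enoate (both epimers at the new carbinol)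
Conditions: OsO4 (cat.), NMO, acetone–H2O, 0 °C to rt
Reagents that add atoms: N-methylmorpholine N-oxide C[N+]1([O-])CCOCC1; water O
Why: In this Upjohn dihydroxylation the monosubstituted vinyl group should react far faster than the electron-poor, hindered trisubstituted enoate, and the configuration of the new carbinol does not matter.

Step 12
Reactants: 20 the terminal diol
Product: 21 methyl (2E,6S)-2-[(1S,2R)-1-[(tert-butyldimethylsilyl)oxy]-2-[(4-methoxybenzyl)oxy]-3-oxopropyl]-8,8-dimethoxy-6-methyloct-2-enoate (C7 aldehyde; C8 spatially unchanged)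
Conditions: NaIO4, THF–pH 7 phosphate buffer, 0 °C to rt; used crude
Reagents that add atoms: none
Why: Periodate glycol cleavage under buffered conditions gives the α-alkoxy aldehyde without epimerisation at C8.

Step 13
Reactants: 21 the C7 aldehyde; 22 methyl acrylate
Product: 23 methyl (2E,6S)-2-[(1S,2S)-1-[(tert-butyldimethylsilyl)oxy]-3-hydroxy-2-[(4-methoxybenzyl)oxy]-4-(methoxycarbonyl)pent-4-en-1-yl]-8,8-dimethoxy-6-methyloct-2-enoate (both C7 epimers)
Conditions: DABCO (1 equiv), neat methyl acrylate (excess), a little MeOH, rt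
Reagents that add atoms: none
Why: Morita–Baylis–Hillman reaction in which the amine–acrylate zwitterion adds to the activated α-alkoxy aldehyde and loss of the amine returns the 2-methylene ester; the C7 carbinol mixture is erased in step 14 and the weak base should leave C8 intact.

Step 14
Reactants: 23 the Morita–Baylis–Hillman adduct
Product: 25 methyl (2E,6S)-2-[(1S,2S,3Z)-5-bromo-1-[(tert-butyldimethylsilyl)oxy]-2-[(4-methoxybenzyl)oxy]-4-(methoxycarbonyl)pent-3-en-1-yl]-8,8-dimethoxy-6-methyloct-2-enoate, via alkoxysulfonium bromide 24 (not isolated)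
Conditions: NBS, Me2S, CH2Cl2, 0 °C; then 23, 0 °C to rt
Reagents that add atoms: N-bromosuccinimide O=C1CCC(=O)N1Br
Why: Corey–Kim-type bromination in which bromide displaces the alkoxysulfonium group in an SN2' sense, transposing the allyl system to the more stable trisubstituted (Z)-2-(bromomethyl)enoate (C8 trans to the ester) and removing the C7 stereocentre.

Step 15
Reactants: 25 the allylic bromide dimethyl acetal
Product: 26 methyl (2E,6S)-2-[(1S,2S,3Z)-5-bromo-1-[(tert-butyldimethylsilyl)oxy]-2-[(4-methoxybenzyl)oxy]-4-(methoxycarbonyl)pent-3-en-1-yl]-6-methyl-8-oxooct-2-enoate (C6 aldehyde)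
Conditions: p-TsOH·H2O (cat.), acetone–H2O, 0 °C to rt
Reagents that add atoms: water O
Why: Acid-catalysed acetal hydrolysis frees the C6 aldehyde, while the hindered secondary TBS ether, the PMB ether and the allylic bromide should survive the mild acid.

Step 16
Reactants: 26 the ω-formyl (Z)-2-(bromomethyl)enoate
Product: 29 methyl (1(10)E,4S,6R,7S,8S,9S)-9-(tert-butyldimethylsilyloxy)-8-(4-methoxybenzyloxy)germacra-1(10),11(13)-dien-12,6-olid-14-oate (trans-fused α-methylene lactone), via allylchromium dichloride 27 (not isolated), via chromium alkoxide 28 (not isolated)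
Conditions: CrCl2 (8 equiv), THF, rt, syringe-pump addition of 26 to about 0.002 M; aq. NH4Cl; p-TsOH (cat.) if any hydroxy ester remains
Reagents that add atoms: none
Why: Two equivalents of CrCl2 reduce the C13–Br bond by successive one-electron transfers to the allylchromium dichloride 27 (trivalent chromium), whose C7=C11 geometry is mobile through reversible 1,3-shifts of the metal, and this adds through its γ-carbon C7 to the chromium-bound C6 aldehyde in a six-membered chair transition state; the reaction type is the Nozaki–Hiyama carbonyl allylation run as an intramolecular Barbier reaction, the established way of closing germacranolide rings from ω-formyl 2-(bromomethyl)alk-2-enoates. The C6–C7 bond formation closes the ten-membered carbocycle (allyl transfer with transposition, C11=C13 reappearing as the exocyclic methylene; helped by high dilution and by the C1=C10 enoate, which holds C2 and C9 cis and turns the chain ends toward each other), and the chromium alkoxide 28 then closes the five-membered lactone by 5-exo-trig attack of O6 on the C12 ester with loss of methoxide. C6 and C7 are created together: their anti relationship (H6 and H7 trans, 6R,7S) is set by the chair in which the C5 chain of the aldehyde and C8 are both pseudo-equatorial, reached from the allylchromium isomer with C8 trans to CH2Cr, and the absolute sense is set by C8, whose C–H lies in the plane of the C7=C11 bond (allylic 1,3-strain) so that C6 arrives on the face anti to the C9 branch. The step needs γ-regioselectivity (given by the closed transition state), anti selectivity and this facial selectivity (the weakest point, resting on substrate control), no loss of the C8 oxygen from the allylmetal (it is kept as an ether, a poor leaving group) and chemoselectivity (CrCl2 does not reduce the trisubstituted enoate or the esters).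

Step 17
Reactants: 29 the macrocyclic lactone with C8 OPMB and C9 OTBS
Product: 30 methyl (1(10)E,4S,6R,7R,8S,9S)-9-(tert-butyldimethylsilyloxy)-8-hydroxygermacra-1(10),11(13)-dien-12,6-olid-14-oate (C7 spatially unchanged)
Conditions: DDQ, CH2Cl2–pH 7 buffer, 0 °C to rt
Reagents that add atoms: none
Why: Oxidative PMB cleavage (hydride abstraction by DDQ, then hydrolysis of the oxocarbenium ion) frees the C8 hydroxyl while the electron-poor alkenes, the lactone and the silyl ether are inert.

Step 18
Reactants: 30 the C8 alcohol; 31 angelic acid [(2Z)-2-methylbut-2-enoic acid]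
Product: 33 methyl (1(10)E,4S,6R,7S,8S,9S)-8-[(2Z)-2-methylbut-2-enoyloxy]-9-(tert-butyldimethylsilyloxy)germacra-1(10),11(13)-dien-12,6-olid-14-oate, via mixed anhydride 32 (not isolated)
Conditions: 31, 2,4,6-trichlorobenzoyl chloride, Et3N, toluene, rt; then 30, toluene, 75 °C
Reagents that add atoms: none
Why: Yamaguchi-type esterification through the preformed mixed anhydride, heated without a nucleophilic catalyst, should acylate the hindered alcohol while keeping the Z (angelate) geometry, and C8 keeps its configuration because its C–O bond is not broken.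

Step 19
Reactants: 33 the C8 angelate with C9 OTBS
Product: 34 methyl (1(10)E,4S,6R,7S,8S,9S)-8-[(2Z)-2-methylbut-2-enoyloxy]-9-hydroxygermacra-1(10),11(13)-dien-12,6-olid-14-oate (target CNP0552150.1)
Conditions: HF·pyridine, pyridine, THF, 0 °C to rt
Reagents that add atoms: none
Why: Buffered fluoride-mediated desilylation should remove the TBS group without acyl migration, lactone opening or conjugate addition to the methylene lactone.

**Compound list**
1 | (S)-citronellal | O=CC[C@@H](C)CCC=C(C)C | starting material
2 | (6S)-8,8-dimethoxy-2,6-dimethyloct-2-ene | COC(OC)C[C@@H](C)CCC=C(C)C | intermediate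
3 | ozonide of 2 [3-[(3S)-5,5-dimethoxy-3-methylpentyl]-5,5-dimethyl-1,2,4-trioxolane] | COC(OC)C[C@@H](C)CCC1OOC(C)(C)O1 | intermediate (not isolated)
4 | (4S)-6,6-dimethoxy-4-methylhexanal | COC(OC)C[C@@H](C)CCC=O | intermediate
5 | (5S)-7,7-dimethoxy-5-methylhept-1-yne | COC(OC)C[C@@H](C)CCC#C | intermediate
6 | lithium acetylide of 5 | COC(OC)C[C@@H](C)CCC#C[Li] | intermediate (not isolated)
7 | (6S)-8,8-dimethoxy-6-methyloct-2-ynal | COC(OC)C[C@@H](C)CCC#CC=O | intermediate
8 | allyl alcohol | C=CCO | starting material
9 | sodium allyloxide | C=CC[O-].[Na+] | intermediate (not isolated)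
10 | allyl 4-methoxybenzyl ether | C=CCOCc1ccc(OC)cc1 | intermediate
11 | (Z)-3-[(4-methoxybenzyl)oxy]allyllithium | [Li]C/C=C\OCc1ccc(OC)cc1 | intermediate (not isolated)
12 | [(Z)-3-[(4-methoxybenzyl)oxy]allyl]diisopinocampheylborane, isopinocampheyl groups from (−)-α-pinene | COc1ccc(CO/C=C\CB([C@H]2C[C@H]3C[C@@H]([C@@H]2C)C3(C)C)[C@H]2C[C@H]3C[C@@H]([C@@H]2C)C3(C)C)cc1 | intermediate (not isolated)
13 | diisopinocampheylborinate of alcohol 14 | COC(OC)C[C@@H](C)CCC#C[C@H](OB([C@H]1C[C@H]2C[C@@H]([C@@H]1C)C2(C)C)[C@H]1C[C@H]2C[C@@H]([C@@H]1C)C2(C)C)[C@@H](OCc1ccc(OC)cc1)C=C | intermediate (not isolated)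
14 | (3S,4S,9S)-11,11-dimethoxy-3-[(4-methoxybenzyl)oxy]-9-methylundec-1-en-5-yn-4-ol | COC(OC)C[C@@H](C)CCC#C[C@H](O)[C@@H](OCc1ccc(OC)cc1)C=C | intermediate
15 | (3S,4R,5E,9S)-11,11-dimethoxy-3-[(4-methoxybenzyl)oxy]-9-methyl-5-(tributylstannyl)undeca-1,5-dien-4-ol | COC(OC)C[C@@H](C)CC/C=C(/[Sn](CCCC)(CCCC)CCCC)[C@H](O)[C@@H](OCc1ccc(OC)cc1)C=C | intermediate
16 | (3S,4R,5E,9S)-5-iodo-11,11-dimethoxy-3-[(4-methoxybenzyl)oxy]-9-methylundeca-1,5-dien-4-ol | COC(OC)C[C@@H](C)CC/C=C(/I)[C@H](O)[C@@H](OCc1ccc(OC)cc1)C=C | intermediate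
17 | tert-butyldimethylsilyl ether of 16 | COC(OC)C[C@@H](C)CC/C=C(/I)[C@H](O[Si](C)(C)C(C)(C)C)[C@@H](OCc1ccc(OC)cc1)C=C | intermediate
18 | C10 alkenyllithium from 17 | COC(OC)C[C@@H](C)CC/C=C(/[Li])[C@H](O[Si](C)(C)C(C)(C)C)[C@@H](OCc1ccc(OC)cc1)C=C | intermediate (not isolated)
19 | methyl (2E,6S)-2-[(1S,2S)-1-[(tert-butyldimethylsilyl)oxy]-2-[(4-methoxybenzyl)oxy]but-3-en-1-yl]-8,8-dimethoxy-6-methyloct-2-enoate | COC(OC)C[C@@H](C)CC/C=C(/C(=O)OC)[C@H](O[Si](C)(C)C(C)(C)C)[C@@H](OCc1ccc(OC)cc1)C=C | intermediate
20 | terminal diol from 19 (both epimers at the new carbinol) | COC(OC)C[C@@H](C)CC/C=C(/C(=O)OC)[C@H](O[Si](C)(C)C(C)(C)C)[C@@H](OCc1ccc(OC)cc1)C(O)CO | intermediate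
21 | C7 aldehyde, methyl (2E,6S)-2-[(1S,2R)-1-[(tert-butyldimethylsilyl)oxy]-2-[(4-methoxybenzyl)oxy]-3-oxopropyl]-8,8-dimethoxy-6-methyloct-2-enoate | COC(OC)C[C@@H](C)CC/C=C(/C(=O)OC)[C@H](O[Si](C)(C)C(C)(C)C)[C@@H](OCc1ccc(OC)cc1)C=O | intermediate
22 | methyl acrylate | C=CC(=O)OC | starting material
23 | Morita–Baylis–Hillman adduct (both C7 epimers) | COC(OC)C[C@@H](C)CC/C=C(/C(=O)OC)[C@H](O[Si](C)(C)C(C)(C)C)[C@@H](OCc1ccc(OC)cc1)C(O)C(=C)C(=O)OC | intermediate
24 | alkoxy(dimethyl)sulfonium bromide of 23 | COC(OC)C[C@@H](C)CC/C=C(/C(=O)OC)[C@H](O[Si](C)(C)C(C)(C)C)[C@@H](OCc1ccc(OC)cc1)C(O[S+](C)C)C(=C)C(=O)OC.[Br-] | intermediate (not isolated)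
25 | (Z)-2-(bromomethyl)enoate dimethyl acetal | COC(OC)C[C@@H](C)CC/C=C(/C(=O)OC)[C@H](O[Si](C)(C)C(C)(C)C)[C@@H](OCc1ccc(OC)cc1)/C=C(\CBr)C(=O)OC | intermediate
26 | ω-formyl (Z)-2-(bromomethyl)enoate (C6 aldehyde) | O=CC[C@@H](C)CC/C=C(/C(=O)OC)[C@H](O[Si](C)(C)C(C)(C)C)[C@@H](OCc1ccc(OC)cc1)/C=C(\CBr)C(=O)OC | intermediate
27 | allylchromium dichloride from 26 (C7=C11 geometry mobile) | O=CC[C@@H](C)CC/C=C(/C(=O)OC)[C@H](O[Si](C)(C)C(C)(C)C)[C@@H](OCc1ccc(OC)cc1)C=C(C[Cr](Cl)Cl)C(=O)OC | intermediate (not isolated)
28 | ring-closed C6 chromium alkoxide (ten-membered carbocycle, 1-(methoxycarbonyl)vinyl on C7) | C=C(C(=O)OC)[C@H]1[C@H](O[Cr](Cl)Cl)C[C@@H](C)CC/C=C(/C(=O)OC)[C@H](O[Si](C)(C)C(C)(C)C)[C@H]1OCc2ccc(OC)cc2 | intermediate (not isolated)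
29 | methyl (1(10)E,4S,6R,7S,8S,9S)-9-(tert-butyldimethylsilyloxy)-8-(4-methoxybenzyloxy)germacra-1(10),11(13)-dien-12,6-olid-14-oate | C=C1C(=O)O[C@@H]2C[C@@H](C)CC/C=C(/C(=O)OC)[C@H](O[Si](C)(C)C(C)(C)C)[C@@H](OCc3ccc(OC)cc3)[C@@H]12 | intermediate
30 | methyl (1(10)E,4S,6R,7R,8S,9S)-9-(tert-butyldimethylsilyloxy)-8-hydroxygermacra-1(10),11(13)-dien-12,6-olid-14-oate | C=C1C(=O)O[C@@H]2C[C@@H](C)CC/C=C(/C(=O)OC)[C@H](O[Si](C)(C)C(C)(C)C)[C@@H](O)[C@@H]12 | intermediate
31 | angelic acid | C/C=C(/C)C(=O)O | starting material
32 | angelic 2,4,6-trichlorobenzoic anhydride | C/C=C(/C)C(=O)OC(=O)c1c(Cl)cc(Cl)cc1Cl | intermediate (not isolated)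
33 | methyl (1(10)E,4S,6R,7S,8S,9S)-8-[(2Z)-2-methylbut-2-enoyloxy]-9-(tert-butyldimethylsilyloxy)germacra-1(10),11(13)-dien-12,6-olid-14-oate | C=C1C(=O)O[C@@H]2C[C@@H](C)CC/C=C(/C(=O)OC)[C@H](O[Si](C)(C)C(C)(C)C)[C@@H](OC(=O)/C(C)=C\C)[C@@H]12 | intermediate
34 | methyl (1(10)E,4S,6R,7S,8S,9S)-8-[(2Z)-2-methylbut-2-enoyloxy]-9-hydroxygermacra-1(10),11(13)-dien-12,6-olid-14-oate (CNP0552150.1) | C=C1C(=O)O[C@@H]2C[C@@H](C)CC/C=C(/C(=O)OC)[C@H](O)[C@@H](OC(=O)/C(C)=C\C)[C@@H]12 | target

**Total step count:** 19 steps.
**Longest linear sequence:** 18 steps, from (S)-citronellal (steps 1–4 and 6–19); step 5 is the one-step side branch.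

**Steps most likely to fail**

Step 16 (ring closure). The likely failures are poor facial selectivity at C7 under substrate control, closure to the cis-fused (syn) series, or intermolecular coupling of the chain. The fallback replaces substrate control by reagent control and sets out from bromo aldehyde 26. This is cyclised under chromium catalysis: CrCl2 as precatalyst, a chiral 1,8-bis(oxazolinyl)carbazole ligand in the antipode that adds to the aldehyde face giving the 6R carbinol, Mn powder as stoichiometric reductant, TMSCl and a hindered amine for turnover, THF, slow addition. This is the known ligand-controlled chromium-catalysed 2-(alkoxycarbonyl)allylation of aldehydes. Because the chair still enforces the anti relationship, the C7 face follows from the ligand-fixed C6 face. The closure should give the ring-closed C6 trimethylsilyl ether, a ten-membered carbocycle bearing the 1-(methoxycarbonyl)vinyl group on C7, F1. Catalytic p-TsOH in wet THF would then remove the trimethylsilyl group and close the lactone, coming back to the route at 29.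

Step 13 (Morita–Baylis–Hillman reaction). The likely failure is slow conversion of the hindered aldehyde under the amine, with epimerisation at C8 or β-elimination of the C9 silyloxy group in the meantime. The fallback sets out from aldehyde 21 and replaces the reversible amine-catalysed process by an irreversible addition of a preformed α-metallated acrylate. This is [1-(methoxycarbonyl)vinyl]diisobutylalane, made from methyl propiolate, i-Bu2AlH and HMPA in THF at 0 °C, and it is added to 21 at −78 °C. The same adduct is formed, so the fallback comes back at 23 and no new compound arises on the way (F0).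

Step 10 (lithiation and carboxylation). The likely failures are loss of the allylic silyloxy group from the alkenyllithium (allene formation), protonation of the anion, or double addition to give a ketone. The fallback sets out from alkenyl iodide 17 and avoids the organolithium altogether. It is a palladium-catalysed methoxycarbonylation: PdCl2(PPh3)2, CO (1 atm), MeOH, Et3N, DMF, 60 °C. Zerovalent palladium inserts into the carbon–iodine bond with retention of geometry, CO inserts, and methanolysis releases the ester. It comes back at 19 and no new compound arises on the way (F0).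

**Further compounds**
F1 | step 16 | ring-closed C6 trimethylsilyl ether: methyl 2-[ten-membered carbocycle]acrylate with C6 OSiMe3, C8 OPMB, C9 OTBS and the C10 methyl ester | C=C(C(=O)OC)[C@H]1[C@H](O[Si](C)(C)C)C[C@@H](C)CC/C=C(/C(=O)OC)[C@H](O[Si](C)(C)C(C)(C)C)[C@H]1OCc2ccc(OC)cc2
F0 | step 13 | none | none
F0 | step 10 | none | none
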